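Ring B (the cyclohexene C1–C9a–C9–C10–C11–C12; stenine numbering, defined below) is grown from a cyclopentene. Dibromocarbene delivers C9a across a tetrasubstituted C1=C9 double bond, and silver-induced electrocyclic opening of the 6,6-dibromobicyclo[3.1.0]hexane gives a 2-bromocyclohexenyl cation that the C13 side-chain amide oxygen captures at C1. One operation thus creates ring B, the quaternary C1–O lactone stereocentre and a C9a–Br handle for the enamine nitrogen. It exploits the triad O–C1–C9a(N)=C9, an allylic ester flanking an amino-substituted alkene carbon. The precursor, a gem-dibromocyclopropane-fused cyclopentane carrying every remaining carbon, is assembled by two Negishi couplings from a commercial bicyclic lactone and a serine-derived iodide.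

Key step: step 14

Remark (numbering): N4; pyrroline C1 (quaternary, O-bearing), C2, C3; azepine C5–C8; enamine carbons C9 and C9a; ring B = C1, C9a, C9, C10 (ethyl), C11 (hydroxyl), C12; fused lactone C12–C13(methyl)–C14(=O)–O–C1; side-chain lactone C18 (O-bearing) to C21 (carbonyl), methyl on C20.

Remark (assumption): dibromocarbene may add to either face of the C1=C9 alkene; both adducts open to the same allyl cation, so 24 is written as the adduct anti to the C12 side chain.

Step 1
Reactants: 1 (1R,5S)-2-oxabicyclo[3.3.0]oct-6-en-3-one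
Product: 3 (1R,4R,5R)-4-methyl-2-oxabicyclo[3.3.0]oct-6-en-3-one, via lithium enolate 2 (not isolated)
Conditions: LiN(iPr)2, THF, −78 °C; MeI, −78 → −40 °C
Reagents that add atoms: iodomethane, CI
Why: The lithium enolate of the cis-fused lactone is methylated on its convex face (enolate alkylation), which places the new methyl group exo and sets C13 as R.

Step 2
Reactants: 3 (1R,4R,5R)-4-methyl-2-oxabicyclo[3.3.0]oct-6-en-3-one
Product: 6 4-methyl-2-oxabicyclo[3.3.0]oct-7-ene-3,6-dione (stereocentres as in 3), via allylic hydroperoxide 4 (not isolated), via allylic peracetate 5 (not isolated)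
Conditions: O2, visible light, tetraphenylporphyrin (cat.), Ac2O, pyridine, DMAP (cat.), CH2Cl2, 20 °C
Reagents that add atoms: oxygen, O=O
Why: Singlet oxygen should attack the alkene on the convex face at the carbon next to the ring fusion with transfer of the convex hydrogen of the ring CH2 group (Schenck ene reaction; abstraction of the ring-fusion hydrogen would place the new alkene at the ring fusion), and acetylation of the hydroperoxide followed by base-induced Kornblum–DeLaMare elimination gives the transposed enone in the same flask without creating a stereocentre.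

Step 3
Reactants: 6 4-methyl-2-oxabicyclo[3.3.0]oct-7-ene-3,6-dione
Product: 7 7-iodo-4-methyl-2-oxabicyclo[3.3.0]oct-7-ene-3,6-dione
Conditions: I2, pyridine/CH2Cl2 (1:1), 0 → 20 °C
Reagents that add atoms: iodine, II
Why: Pyridine-mediated α-iodination of the enone (conjugate addition of pyridine, iodination of the enolate, elimination) installs the C9 iodide needed for cross-coupling under conditions too weakly basic to eliminate the γ-acyloxy group.

Step 4
Reactants: 7 7-iodo-4-methyl-2-oxabicyclo[3.3.0]oct-7-ene-3,6-dione; 8 4-chlorobutylzinc bromide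
Product: 9 7-(4-chlorobutyl)-4-methyl-2-oxabicyclo[3.3.0]oct-7-ene-3,6-dione
Conditions: PdCl2(dppf) (5 mol %), THF, 20 → 40 °C
Reagents that add atoms: none
Why: Negishi coupling of the α-iodoenone with the primary alkylzinc reagent attaches the C5–C8 chain without added base, so the ketone with its β-acyloxy group is not exposed to E1cB conditions, and the alkyl chloride is inert to zerovalent palladium under these conditions.

Step 5
Reactants: 9 7-(4-chlorobutyl)-4-methyl-2-oxabicyclo[3.3.0]oct-7-ene-3,6-dione
Product: 11 7-(4-chlorobutyl)-8-ethyl-4-methyl-3-oxo-2-oxabicyclo[3.3.0]oct-6-en-6-yl trifluoromethanesulfonate (ethyl trans to the lactone oxygen), via lithium enolate 10 (not isolated)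
Conditions: Et2CuLi (from EtLi and CuI), Et2O, −78 °C; then Comins' reagent, THF, −78 → −20 °C
Reagents that add atoms: lithium diethylcuprate, [Li+].CC[Cu-]CC; Comins' reagent (N-(5-chloropyridin-2-yl)-bis(trifluoromethanesulfonyl)imide), O=S(=O)(N(c1ccc(Cl)cn1)S(=O)(=O)C(F)(F)F)C(F)(F)F
Why: The Gilman cuprate adds to C10 on the convex face, anti to the γ-lactone oxygen, which sets C10 (S, ethyl trans to O11), and O-sulfonylation of the regiodefined enolate locks the tetrasubstituted C1=C9 double bond (conjugate addition with enolate trapping).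

Step 6
Reactants: 11 the enol triflate lactone
Product: 12 (2R)-2-[3-(4-chlorobutyl)-4-ethyl-5-hydroxy-2-(trifluoromethylsulfonyloxy)cyclopent-2-en-1-yl]-N,N-dimethylpropanamide (1,5-cis; 4,5-trans)
Conditions: Me2NH·HCl, AlMe3, CH2Cl2, 0 → 20 °C; aq. potassium sodium tartrate work-up
Reagents that add atoms: dimethylamine hydrochloride, C[NH2+]C.[Cl-]
Why: The aluminium amide opens the strained cis-fused lactone by acyl substitution (Weinreb aminolysis) without touching C11, C12 or C13, and gives a tertiary amide that does not relactonise under neutral conditions and later serves as the internal oxygen nucleophile.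

Step 7
Reactants: 12 the hydroxy amide
Product: 13 tert-butyldimethylsilyl ether of 12
Conditions: TBSOTf, 2,6-lutidine, CH2Cl2, −40 → 0 °C
Reagents that add atoms: tert-butyldimethylsilyl trifluoromethanesulfonate, CC(C)(C)[Si](C)(C)OS(=O)(=O)C(F)(F)F
Why: Silylation of the hindered secondary alcohol with the silyl triflate protects O11 against carbene attack in step 13 and against acyl migration in the basic step 15 (silyl ether formation).

Step 8
Reactants: 14 tert-butyl (R)-4-formyl-2,2-dimethyl-1,3-oxazolidine-3-carboxylate; 15 ethyl 2-(bromomethyl)acrylate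
Product: 18 tert-butyl (4R)-2,2-dimethyl-4-[(2S)-4-methylidene-5-oxooxolan-2-yl]-1,3-oxazolidine-3-carboxylate, via allylzinc bromide 16 (not isolated), via zinc alkoxide 17 (not isolated)
Conditions: Zn dust (activated), THF, 45 °C; aq. NH4Cl work-up
Reagents that add atoms: none
Why: The Dreiding–Schmidt reaction should add the ester-substituted allylzinc reagent to the aldehyde anti to the C–N bond (Felkin–Anh, non-chelated N-Boc oxazolidine), which sets C18 as S, and the zinc alkoxide closes the α-methylene-γ-lactone in the same flask.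

Step 9
Reactants: 18 the α-methylene lactone
Product: 19 tert-butyl (4R)-2,2-dimethyl-4-[(2S,4S)-4-methyl-5-oxooxolan-2-yl]-1,3-oxazolidine-3-carboxylate
Conditions: H2 (1 atm), Pd/C, EtOAc, 20 °C
Reagents that add atoms: none
Why: Heterogeneous hydrogenation should deliver hydrogen to the exocyclic alkene from the lactone face opposite the bulky C18 substituent, so the methyl group ends cis to it and C20 is set as S.

Step 10
Reactants: 19 the cis-methyl lactone
Product: 20 tert-butyl N-[(1R)-2-hydroxy-1-[(2S,4S)-4-methyl-5-oxooxolan-2-yl]ethyl]carbamate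
Conditions: TsOH·H2O (cat.), MeOH, 20 °C
Reagents that add atoms: none
Why: Acid-catalysed transacetalisation with methanol removes the N,O-isopropylidene group while the carbamate and the γ-lactone are stable to these conditions (acetal cleavage).

Step 11
Reactants: 20 the N-Boc amino alcohol
Product: 21 tert-butyl N-[(1S)-2-iodo-1-[(2S,4S)-4-methyl-5-oxooxolan-2-yl]ethyl]carbamate
Conditions: I2, PPh3, imidazole, CH2Cl2, 0 °C
Reagents that add atoms: iodine, II
Why: Appel-type iodination (Garegg–Samuelsson conditions) converts the primary alcohol into the iodide at 0 °C without cyclisation of the neighbouring carbamate and without touching a stereocentre.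

Step 12
Reactants: 13 the silylated enol triflate amide; 21 the iodide
Product: 23 (2R)-2-[2-[(2R)-2-(tert-butoxycarbonylamino)-2-[(2S,4S)-4-methyl-5-oxooxolan-2-yl]ethyl]-3-(4-chlorobutyl)-4-ethyl-5-(tert-butyldimethylsilyloxy)cyclopent-2-en-1-yl]-N,N-dimethylpropanamide, via alkylzinc iodide 22 (not isolated)
Conditions: Zn dust (I2-activated), DMF, 20 °C; then 13, Pd2(dba)3 (2.5 mol %), SPhos (10 mol %), 45 °C
Reagents that add atoms: none
Why: Zinc inserts into the primary C–I bond to give a β-amido alkylzinc iodide that resists β-elimination (Jackson-type reagent), and Negishi coupling with the enol triflate forms the C1–C2 bond with retention of all stereocentres and tolerance of lactone, amide and alkyl chloride.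

Step 13
Reactants: 23 the tetrasubstituted cyclopentene
Product: 24 6,6-dibromobicyclo[3.1.0]hexane formed across C1=C9 of 23
Conditions: CHBr3, 50% aq. NaOH, BnEt3NCl (cat.), CH2Cl2, 0 °C; used crude and cold
Reagents that add atoms: bromoform, BrC(Br)Br
Why: Dibromocarbene generated at the interface under phase-transfer conditions (Makosza cyclopropanation) should add to the electron-rich tetrasubstituted alkene faster than hydroxide, which stays in the aqueous phase, attacks the lactone or the carbamate, and facial selectivity is irrelevant because both adducts give the same cation in step 14.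

Step 14
Reactants: 24 the gem-dibromocyclopropane
Product: 26 ring-expanded 9a-bromo lactone, via iminium ether triflate 25 (not isolated)
Conditions: AgOTf, CH2Cl2/CF3CH2OH (4:1), −20 → 20 °C, dark; then THF/H2O, 20 °C
Reagents that add atoms: water, O
Why: Silver-assisted loss of the endo bromide is concerted with disrotatory two-electron electrocyclic opening of the C1–C9 bond, so the cyclopentane becomes the six-membered 2-bromoallyl cation C1–C9a(Br)–C9 of ring B (one-carbon ring expansion; both termini become planar, so the cyclopropane configuration does not matter). The closest known reaction type is the silver-promoted ring opening of ring-fused gem-dihalocyclopropanes with capture of the halo-allyl cation by a tethered heteroatom nucleophile. The amide oxygen, held on C12 through C13, attacks C1 in a 5-exo-trig closure to the iminium ether 25, which water hydrolyses at the iminium carbon to the γ-lactone with release of dimethylamine, so that 26 carries the C9a–Br alkene, the C1/C12 cis-fused lactone and all other groups of 24 unchanged. The new C1 stereocentre is controlled by C12, because the tether reaches only the face cis to the C12–C13 bond and so gives the cis-fused lactone (C1 R). Regioselectivity for C1 over C9 is secured by ring size, since attack at C9 would need a bridged seven-membered ring, and the C9a–Br alkene ends up where the enamine is required. The step needs capture at C1 by the amide oxygen to outrun both proton loss from the cation and the slower six-membered closure by the less nucleophilic carbamate oxygen, which the tertiary amide, the non-basic medium and the absence of free hydroxyl groups (O11 is silylated) should secure.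

Step 15
Reactants: 26 the ring-expanded 9a-bromo lactone
Product: 27 N-Boc enecarbamate (pyrroline ring closed by the N4–C9a bond)
Conditions: CuI (20 mol %), MeNHCH2CH2NHMe (40 mol %), Cs2CO3, THF, 70 °C
Reagents that add atoms: none
Why: Copper-catalysed intramolecular N-vinylation of the carbamate (Goldberg–Buchwald amidation of an alkenyl bromide) closes the five-membered ring in a 5-exo mode with the C9=C9a double bond kept in place, while the carbonate base is too weak to epimerise the lactones and the silyl ether on O11 excludes acyl migration.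

Step 16
Reactants: 27 the N-Boc enecarbamate
Product: 31 CNP0154902.3 (target), via iminium trifluoroacetate 28 (not isolated), via iodo imine 29 (not isolated), via tricyclic iminium iodide 30 (not isolated)
Conditions: TFA/H2O (9:1), 0 → 20 °C; evaporate; K2CO3, KI, MeCN, 60 °C
Reagents that add atoms: none
Why: Aqueous trifluoroacetic acid removes the Boc and silyl groups to leave the cyclic iminium salt, and after neutralisation the imine nitrogen is alkylated by the alkyl iodide formed in situ (Finkelstein) in a 7-exo-tet closure, N-alkylation being preferred over C-alkylation because the enamine tautomer is minor and its β-carbon C9 is fully substituted, and loss of the only α-proton (at C9) gives the tetrasubstituted enamine.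

Compound list
1 | (1R,5S)-2-oxabicyclo[3.3.0]oct-6-en-3-one | O=C1C[C@H]2C=CC[C@H]2O1 | starting material
2 | lithium enolate of 1 | [Li]OC1=C[C@H]2C=CC[C@H]2O1 | intermediate
3 | (1R,4R,5R)-4-methyl-2-oxabicyclo[3.3.0]oct-6-en-3-one (methyl exo) | O=C1[C@H](C)[C@H]2C=CC[C@H]2O1 | intermediate
4 | 6-hydroperoxy-4-methyl-2-oxabicyclo[3.3.0]oct-7-en-3-one (OOH on the convex face) | O=C1[C@H](C)[C@H]2[C@H](OO)C=C[C@H]2O1 | intermediate
5 | O-acetyl derivative (peracetate) of 4 | O=C1[C@H](C)[C@H]2[C@H](OOC(C)=O)C=C[C@H]2O1 | intermediate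
6 | 4-methyl-2-oxabicyclo[3.3.0]oct-7-ene-3,6-dione | O=C1[C@H](C)[C@H]2C(=O)C=C[C@H]2O1 | intermediate
7 | 7-iodo-4-methyl-2-oxabicyclo[3.3.0]oct-7-ene-3,6-dione | O=C1[C@H](C)[C@H]2C(=O)C(I)=C[C@H]2O1 | intermediate
8 | 4-chlorobutylzinc bromide | ClCCCC[Zn]Br | starting material
9 | 7-(4-chlorobutyl)-4-methyl-2-oxabicyclo[3.3.0]oct-7-ene-3,6-dione | O=C1[C@H](C)[C@H]2C(=O)C(CCCCCl)=C[C@H]2O1 | intermediate
10 | lithium enolate after ethyl addition (8-ethyl exo) | O=C1[C@H](C)[C@H]2C(O[Li])=C(CCCCCl)[C@H](CC)[C@H]2O1 | intermediate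
11 | 7-(4-chlorobutyl)-8-ethyl-4-methyl-3-oxo-2-oxabicyclo[3.3.0]oct-6-en-6-yl trifluoromethanesulfonate | O=C1[C@H](C)[C@H]2C(OS(=O)(=O)C(F)(F)F)=C(CCCCCl)[C@H](CC)[C@H]2O1 | intermediate
12 | (2R)-2-[3-(4-chlorobutyl)-4-ethyl-5-hydroxy-2-(trifluoromethylsulfonyloxy)cyclopent-2-en-1-yl]-N,N-dimethylpropanamide | CN(C)C(=O)[C@H](C)[C@H]1C(OS(=O)(=O)C(F)(F)F)=C(CCCCCl)[C@H](CC)[C@H]1O | intermediate
13 | tert-butyldimethylsilyl ether of 12 | CN(C)C(=O)[C@H](C)[C@H]1C(OS(=O)(=O)C(F)(F)F)=C(CCCCCl)[C@H](CC)[C@H]1O[Si](C)(C)C(C)(C)C | intermediate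
14 | tert-butyl (R)-4-formyl-2,2-dimethyl-1,3-oxazolidine-3-carboxylate | CC(C)(C)OC(=O)N1[C@@H](C=O)COC1(C)C | starting material
15 | ethyl 2-(bromomethyl)acrylate | C=C(CBr)C(=O)OCC | starting material
16 | [2-(ethoxycarbonyl)allyl]zinc bromide | CCOC(=O)C(=C)C[Zn]Br | intermediate
17 | zinc alkoxide of the anti homoallylic alcohol | CC(C)(C)OC(=O)N1[C@@H]([C@@H](O[Zn]Br)CC(=C)C(=O)OCC)COC1(C)C | intermediate
18 | tert-butyl (4R)-2,2-dimethyl-4-[(2S)-4-methylidene-5-oxooxolan-2-yl]-1,3-oxazolidine-3-carboxylate | CC(C)(C)OC(=O)N1[C@@H]([C@@H]2CC(=C)C(=O)O2)COC1(C)C | intermediate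
19 | tert-butyl (4R)-2,2-dimethyl-4-[(2S,4S)-4-methyl-5-oxooxolan-2-yl]-1,3-oxazolidine-3-carboxylate | CC(C)(C)OC(=O)N1[C@@H]([C@@H]2C[C@H](C)C(=O)O2)COC1(C)C | intermediate
20 | tert-butyl N-[(1R)-2-hydroxy-1-[(2S,4S)-4-methyl-5-oxooxolan-2-yl]ethyl]carbamate | CC(C)(C)OC(=O)N[C@H](CO)[C@@H]1C[C@H](C)C(=O)O1 | intermediate
21 | tert-butyl N-[(1S)-2-iodo-1-[(2S,4S)-4-methyl-5-oxooxolan-2-yl]ethyl]carbamate | CC(C)(C)OC(=O)N[C@H](CI)[C@@H]1C[C@H](C)C(=O)O1 | intermediate
22 | alkylzinc iodide from 21 | CC(C)(C)OC(=O)N[C@H](C[Zn]I)[C@@H]1C[C@H](C)C(=O)O1 | intermediate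
23 | tetrasubstituted cyclopentene (amide, silyl ether, C1 side chain, C9 chlorobutyl) | CN(C)C(=O)[C@H](C)[C@H]1C(C[C@@H](NC(=O)OC(C)(C)C)[C@@H]2C[C@H](C)C(=O)O2)=C(CCCCCl)[C@H](CC)[C@H]1O[Si](C)(C)C(C)(C)C | intermediate
24 | 6,6-dibromobicyclo[3.1.0]hexane across C1–C9 of 23 | CN(C)C(=O)[C@H](C)[C@H]1[C@]2(C[C@@H](NC(=O)OC(C)(C)C)[C@@H]3C[C@H](C)C(=O)O3)C(Br)(Br)[C@]2(CCCCCl)[C@H](CC)[C@H]1O[Si](C)(C)C(C)(C)C | intermediate
25 | ring-expanded iminium ether triflate | CC[C@H]1C(CCCCCl)=C(Br)[C@]2(C[C@@H](NC(=O)OC(C)(C)C)[C@@H]3C[C@H](C)C(=O)O3)OC(=[N+](C)C)[C@H](C)[C@@H]2[C@@H]1O[Si](C)(C)C(C)(C)C.[O-]S(=O)(=O)C(F)(F)F | intermediate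
26 | ring-expanded 9a-bromo lactone | CC[C@H]1C(CCCCCl)=C(Br)[C@]2(C[C@@H](NC(=O)OC(C)(C)C)[C@@H]3C[C@H](C)C(=O)O3)OC(=O)[C@H](C)[C@@H]2[C@@H]1O[Si](C)(C)C(C)(C)C | intermediate
27 | N-Boc enecarbamate (pyrroline closed) | CC[C@H]1C(CCCCCl)=C2N(C(=O)OC(C)(C)C)[C@@H]([C@@H]3C[C@H](C)C(=O)O3)C[C@]24OC(=O)[C@H](C)[C@@H]4[C@@H]1O[Si](C)(C)C(C)(C)C | intermediate
28 | deprotected 1-pyrrolinium trifluoroacetate | CC[C@H]1C(CCCCCl)C2=[NH+][C@@H]([C@@H]3C[C@H](C)C(=O)O3)C[C@]24OC(=O)[C@H](C)[C@@H]4[C@@H]1O.[O-]C(=O)C(F)(F)F | intermediate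
29 | iodo imine | CC[C@H]1C(CCCCI)C2=N[C@@H]([C@@H]3C[C@H](C)C(=O)O3)C[C@]24OC(=O)[C@H](C)[C@@H]4[C@@H]1O | intermediate
30 | tricyclic iminium iodide | CC[C@H]1C2C3=[N+](CCCC2)[C@@H]([C@@H]2C[C@H](C)C(=O)O2)C[C@]32OC(=O)[C@H](C)[C@@H]2[C@@H]1O.[I-] | intermediate
31 | CNP0154902.3 | CC[C@H]1C2=C3N(CCCC2)[C@@H]([C@@H]2C[C@H](C)C(=O)O2)C[C@]32OC(=O)[C@H](C)[C@@H]2[C@@H]1O | target

Total step count: 16. Longest linear sequence: 12 steps (steps 1–7 and 12–16).

Steps most likely to fail

Step 14. The cation may lose a proton to give bromodienes, or the dibromide may ionise too early (during carbene transfer or handling), before silver and the amide can act together. The fallback changes the halogen so that ionisation happens only on demand. It sets out from 23: dichlorocarbene (CHCl3, 50% aq. NaOH, BnEt3NCl) should give the thermally inert dichlorocyclopropane F1. AgBF4 in CF3CH2OH at 50 °C then triggers the same ring expansion with amide capture, giving the chloro iminium ether tetrafluoroborate F2, which water hydrolyses to the 9a-chloro lactone F3. Because alkenyl chlorides respond poorly to copper, the carbamate N-vinylation is run under palladium catalysis (Pd2(dba)3, tBuXPhos, K3PO4, tert-amyl alcohol, 90 °C), and the route comes back at 27.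

Step 15. Oxidative addition at the congested tetrasubstituted alkenyl bromide may be too slow, so that protodebromination or decomposition of the carbamate takes over. The fallback makes the C9a–N bond by condensation instead of coupling. It sets out from 26: Miyaura borylation (B2pin2, PdCl2(dppf), KOAc, dioxane, 80 °C) gives the alkenyl pinacol boronate F4, and NaBO3·4H2O in THF/H2O oxidises it to the C9a ketone F5 (the C9 configuration is inconsequential). TFA/H2O removes the Boc and silyl groups to give the amino ketone trifluoroacetate F6, whose ammonium group condenses with the ketone, and the route comes back at 28 inside step 16.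

Step 12. β-Elimination of the carbamate from the zinc reagent, or slow transmetalation to the congested alkenylpalladium intermediate, may consume 22 without coupling. The fallback avoids a preformed organozinc. It sets out from 13 and 21: a nickel-catalysed reductive cross-electrophile coupling (NiBr2·glyme, 4,4'-di-tert-butyl-2,2'-bipyridine, Mn powder, NaI, DMA, 40 °C), in which the alkyl radical from 21 is captured at nickel, should give 23 directly, where the route comes back; no new compound is involved.

Further compounds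
F1 | step 14 | 6,6-dichlorobicyclo[3.1.0]hexane analogue of 24 | CN(C)C(=O)[C@H](C)[C@H]1[C@]2(C[C@@H](NC(=O)OC(C)(C)C)[C@@H]3C[C@H](C)C(=O)O3)C(Cl)(Cl)[C@]2(CCCCCl)[C@H](CC)[C@H]1O[Si](C)(C)C(C)(C)C
F2 | step 14 | chloro iminium ether tetrafluoroborate | CC[C@H]1C(CCCCCl)=C(Cl)[C@]2(C[C@@H](NC(=O)OC(C)(C)C)[C@@H]3C[C@H](C)C(=O)O3)OC(=[N+](C)C)[C@H](C)[C@@H]2[C@@H]1O[Si](C)(C)C(C)(C)C.F[B-](F)(F)F
F3 | step 14 | 9a-chloro analogue of 26 | CC[C@H]1C(CCCCCl)=C(Cl)[C@]2(C[C@@H](NC(=O)OC(C)(C)C)[C@@H]3C[C@H](C)C(=O)O3)OC(=O)[C@H](C)[C@@H]2[C@@H]1O[Si](C)(C)C(C)(C)C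
F4 | step 15 | C9a pinacol boronate | CC[C@H]1C(CCCCCl)=C(B2OC(C)(C)C(C)(C)O2)[C@]3(C[C@@H](NC(=O)OC(C)(C)C)[C@@H]4C[C@H](C)C(=O)O4)OC(=O)[C@H](C)[C@@H]3[C@@H]1O[Si](C)(C)C(C)(C)C
F5 | step 15 | C9a ketone (α-acyloxy ketone) | CC[C@H]1[C@H](CCCCCl)C(=O)[C@]2(C[C@@H](NC(=O)OC(C)(C)C)[C@@H]3C[C@H](C)C(=O)O3)OC(=O)[C@H](C)[C@@H]2[C@@H]1O[Si](C)(C)C(C)(C)C
F6 | step 15 | amino ketone trifluoroacetate | CC[C@H]1[C@H](CCCCCl)C(=O)[C@]2(C[C@@H]([NH3+])[C@@H]3C[C@H](C)C(=O)O3)OC(=O)[C@H](C)[C@@H]2[C@@H]1O.[O-]C(=O)C(F)(F)F
F0 | step 12 | none | none
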